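The central hexasubstituted benzene ring, with its four methoxy groups, is a masked 2,5-dimethoxy-1,4-benzoquinone. Its two para-related oxygen-bearing carbons, one ortho to each indolyl carbon, become quinone carbonyls, which turns the ring carbon destined to carry the 5-methoxyindol-3-yl group into an electrophilic C–H site. The key step adds the nucleophilic C3–H of 5-methoxyindole to that carbon of a 2-indolyl-3,6-dichloro-1,4-benzoquinone and reoxidizes in the same flask, so the indole C3–aryl bond forms without a halide or metal on either partner. In the precursor the chlorines stand in for two methoxy groups and the second indole carries its phenol as a benzyl ether.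

Key step: step 2

Remark: the target has no stereocentre and no stereogenic axis; compounds 1, 2 and 5 are taken as commercial.

Step 1
Reactants: 1 2,5-dichloro-1,4-benzoquinone; 2 5-(benzyloxy)-1H-indole
Product: 4 2-[5-(benzyloxy)-1H-indol-3-yl]-3,6-dichloro-1,4-benzoquinone, via dichlorohydroquinone adduct 3 (not isolated)
Conditions: AcOH/THF, rt; then DDQ, rt
Reagents that add atoms: none
Why: Acid-promoted Michael addition of indole C3 to an unsubstituted carbon of quinone 1 should give hydroquinone 3 after tautomerization, and DDQ dehydrogenation restores the quinone; product 4 is much less electrophilic than 1 because of its indolyl donor, so the reaction should stop at mono-addition.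

Step 2
Reactants: 4 2-[5-(benzyloxy)-1H-indol-3-yl]-3,6-dichloro-1,4-benzoquinone; 5 5-methoxy-1H-indole
Product: 7 2-[5-(benzyloxy)-1H-indol-3-yl]-3,6-dichloro-5-(5-methoxy-1H-indol-3-yl)-1,4-benzoquinone, via bis(indolyl)dichlorohydroquinone 6 (not isolated)
Conditions: AcOH, rt; then DDQ, THF, rt
Reagents that add atoms: none
Why: In acetic acid the activated quinone 4 is attacked at its only C–H ring carbon by C3 of 5-methoxyindole (the enamine β-carbon), and loss of the indole C3 proton followed by enolization gives hydroquinone 6, which DDQ dehydrogenates to quinone 7. The closest known reaction type is the acid-promoted Michael addition of indoles to 2,5-dichloro-1,4-benzoquinone with subsequent DDQ oxidation, the standard entry to bis(indolyl)quinones of the asterriquinone family. No ring is closed and no stereocentre is formed; in the target each indolyl carbon of the central ring lies between two identical methoxy-bearing carbons, so neither biaryl axis is stereogenic. The step needs site selectivity on the quinone: the attacked carbon is β to the carbonyl that is cross-conjugated with, and therefore not deactivated by, the first indolyl donor, and as the sole unsubstituted position it should react by addition rather than by addition–elimination at the chlorine-bearing carbons. On the indole side C3 is the most nucleophilic position, and a modest excess of 5 with late addition of DDQ should limit oxidative loss of the electron-rich indole.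

Step 3
Reactants: 7 2-[5-(benzyloxy)-1H-indol-3-yl]-3,6-dichloro-5-(5-methoxy-1H-indol-3-yl)-1,4-benzoquinone
Product: 8 2-[5-(benzyloxy)-1H-indol-3-yl]-3,6-dimethoxy-5-(5-methoxy-1H-indol-3-yl)-1,4-benzoquinone
Conditions: NaOMe, MeOH/THF, 0 °C to rt
Reagents that add atoms: sodium methoxide, [Na+].[O-]C
Why: Twofold addition–elimination (vinylogous acyl substitution) of methoxide at the two chlorine-bearing carbons, each β to a quinone carbonyl, should replace both chlorides by methoxy, while the benzyl ether and the indole rings are inert to methoxide.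

Step 4
Reactants: 8 2-[5-(benzyloxy)-1H-indol-3-yl]-3,6-dimethoxy-5-(5-methoxy-1H-indol-3-yl)-1,4-benzoquinone
Product: 10 5-(benzyloxy)-3-[2,3,5,6-tetramethoxy-4-(5-methoxy-1H-indol-3-yl)phenyl]-1H-indole, via dimethoxyhydroquinone 9 (not isolated)
Conditions: Na2S2O4, THF/H2O, rt; then Me2SO4, K2CO3, acetone, reflux, N2
Reagents that add atoms: dimethyl sulfate, COS(=O)(=O)OC
Why: Dithionite reduction of the quinone gives hydroquinone 9, whose two phenolic hydroxyls undergo Williamson O-methylation with dimethyl sulfate under a carbonate base too weak to deprotonate the indole N–H, so N-methylation should be avoided.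

Step 5
Reactants: 10 5-(benzyloxy)-3-[2,3,5,6-tetramethoxy-4-(5-methoxy-1H-indol-3-yl)phenyl]-1H-indole
Product: 11 3-[2,3,5,6-tetramethoxy-4-(5-methoxy-1H-indol-3-yl)phenyl]-1H-indol-5-ol
Conditions: H2 (1 atm), Pd/C, EtOAc/MeOH, rt
Reagents that add atoms: none
Why: Catalytic hydrogenolysis of the benzyl aryl ether over Pd/C should free the 5-hydroxy group while the methyl ethers and both indole rings stay untouched at room temperature and one atmosphere of hydrogen.

Compound list
1 | 2,5-dichloro-1,4-benzoquinone | O=C1C(Cl)=CC(=O)C(Cl)=C1 | starting material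
2 | 5-(benzyloxy)-1H-indole | c1ccc(COc2ccc3[nH]ccc3c2)cc1 | starting material
3 | 2-[5-(benzyloxy)-1H-indol-3-yl]-3,6-dichlorobenzene-1,4-diol | Oc1cc(Cl)c(O)c(-c2c[nH]c3ccc(OCc4ccccc4)cc23)c1Cl | intermediate
4 | 2-[5-(benzyloxy)-1H-indol-3-yl]-3,6-dichloro-1,4-benzoquinone | O=C1C=C(Cl)C(=O)C(-c2c[nH]c3ccc(OCc4ccccc4)cc23)=C1Cl | intermediate
5 | 5-methoxy-1H-indole | COc1ccc2[nH]ccc2c1 | starting material
6 | 2-[5-(benzyloxy)-1H-indol-3-yl]-3,6-dichloro-5-(5-methoxy-1H-indol-3-yl)benzene-1,4-diol | COc1ccc2[nH]cc(-c3c(O)c(Cl)c(-c4c[nH]c5ccc(OCc6ccccc6)cc45)c(O)c3Cl)c2c1 | intermediate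
7 | 2-[5-(benzyloxy)-1H-indol-3-yl]-3,6-dichloro-5-(5-methoxy-1H-indol-3-yl)-1,4-benzoquinone | COc1ccc2[nH]cc(C3=C(Cl)C(=O)C(-c4c[nH]c5ccc(OCc6ccccc6)cc45)=C(Cl)C3=O)c2c1 | intermediate
8 | 2-[5-(benzyloxy)-1H-indol-3-yl]-3,6-dimethoxy-5-(5-methoxy-1H-indol-3-yl)-1,4-benzoquinone | COc1ccc2[nH]cc(C3=C(OC)C(=O)C(-c4c[nH]c5ccc(OCc6ccccc6)cc45)=C(OC)C3=O)c2c1 | intermediate
9 | 2-[5-(benzyloxy)-1H-indol-3-yl]-3,6-dimethoxy-5-(5-methoxy-1H-indol-3-yl)benzene-1,4-diol | COc1ccc2[nH]cc(-c3c(O)c(OC)c(-c4c[nH]c5ccc(OCc6ccccc6)cc45)c(O)c3OC)c2c1 | intermediate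
10 | 5-(benzyloxy)-3-[2,3,5,6-tetramethoxy-4-(5-methoxy-1H-indol-3-yl)phenyl]-1H-indole | COc1ccc2[nH]cc(-c3c(OC)c(OC)c(-c4c[nH]c5ccc(OCc6ccccc6)cc45)c(OC)c3OC)c2c1 | intermediate
11 | 3-[2,3,5,6-tetramethoxy-4-(5-methoxy-1H-indol-3-yl)phenyl]-1H-indol-5-ol | COc1ccc2[nH]cc(-c3c(OC)c(OC)c(-c4c[nH]c5ccc(O)cc45)c(OC)c3OC)c2c1 | target

Total step count: 5
Longest linear sequence: 5 steps (from 1 and 2 to 11)

Steps most likely to fail

Step 2. The conjugate addition may stall because the first indolyl donor lowers the electrophilicity of the quinone, and the electron-rich 5-methoxyindole may be lost to acid-induced oligomerization or to over-oxidation by DDQ. The fallback makes the same bond by base-mediated addition–elimination on a perhalogenated quinone. It sets out from 2: tetrabromo-1,4-benzoquinone (commercial, O=C1C(Br)=C(Br)C(=O)C(Br)=C1Br) and 2 with Cs2CO3 in MeCN at room temperature should give 2-[5-(benzyloxy)-1H-indol-3-yl]-3,5,6-tribromo-1,4-benzoquinone F1. A second Cs2CO3-mediated substitution with 5 should displace the bromide para to the first indolyl group, the one β to the carbonyl not deactivated by that donor, to give 2-[5-(benzyloxy)-1H-indol-3-yl]-3,6-dibromo-5-(5-methoxy-1H-indol-3-yl)-1,4-benzoquinone F2. NaOMe in MeOH/THF then replaces both remaining bromides, and the route is rejoined at 8.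

Step 3. The second chloride displacement may be slow once the first methoxy group and partial N–H deprotonation have deactivated the ring, and adventitious hydroxide or demethylation by methoxide may carry the material on to hydroxyquinones. The fallback accepts full hydrolysis instead. It sets out from 7: NaOH in MeOH/H2O at reflux followed by acidification should give 2-[5-(benzyloxy)-1H-indol-3-yl]-3,6-dihydroxy-5-(5-methoxy-1H-indol-3-yl)-1,4-benzoquinone F3. Its two acidic vinylogous-acid hydroxyls are then O-methylated with TMSCHN2 in MeOH/toluene, conditions that leave the indole N–H alone, and the route is rejoined at 8.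

Step 4. The hydroquinone may reoxidize to the quinone under basic conditions before it is alkylated, the two hindered hydroxyls may methylate incompletely under the mild carbonate base, and forcing conditions would bring competing N-methylation of the indoles. The fallback masks both nitrogens so that a strong base can be used. It sets out from 8: Boc2O and DMAP in MeCN should give the bis(N-Boc) dimethoxyquinone F4. Na2S2O4 reduction gives the bis(N-Boc) dimethoxyhydroquinone F5, which is methylated directly with NaH and MeI in DMF at 0 °C to give the bis(N-Boc) tetramethoxybenzene F6. K2CO3 in MeOH at reflux removes both carbamates, and the route is rejoined at 10.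

Further compounds
F1 | step 2 | 2-[5-(benzyloxy)-1H-indol-3-yl]-3,5,6-tribromo-1,4-benzoquinone | O=C1C(Br)=C(Br)C(=O)C(-c2c[nH]c3ccc(OCc4ccccc4)cc23)=C1Br
F2 | step 2 | 2-[5-(benzyloxy)-1H-indol-3-yl]-3,6-dibromo-5-(5-methoxy-1H-indol-3-yl)-1,4-benzoquinone | COc1ccc2[nH]cc(C3=C(Br)C(=O)C(-c4c[nH]c5ccc(OCc6ccccc6)cc45)=C(Br)C3=O)c2c1
F3 | step 3 | 2-[5-(benzyloxy)-1H-indol-3-yl]-3,6-dihydroxy-5-(5-methoxy-1H-indol-3-yl)-1,4-benzoquinone | COc1ccc2[nH]cc(C3=C(O)C(=O)C(-c4c[nH]c5ccc(OCc6ccccc6)cc45)=C(O)C3=O)c2c1
F4 | step 4 | tert-butyl 5-(benzyloxy)-3-{4-[1-(tert-butoxycarbonyl)-5-methoxyindol-3-yl]-2,5-dimethoxy-3,6-dioxocyclohexa-1,4-dien-1-yl}indole-1-carboxylate | COc1ccc2c(c1)c(C1=C(OC)C(=O)C(c3cn(C(=O)OC(C)(C)C)c4ccc(OCc5ccccc5)cc34)=C(OC)C1=O)cn2C(=O)OC(C)(C)C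
F5 | step 4 | tert-butyl 5-(benzyloxy)-3-{4-[1-(tert-butoxycarbonyl)-5-methoxyindol-3-yl]-2,5-dihydroxy-3,6-dimethoxyphenyl}indole-1-carboxylate | COc1ccc2c(c1)c(-c1c(O)c(OC)c(-c3cn(C(=O)OC(C)(C)C)c4ccc(OCc5ccccc5)cc34)c(O)c1OC)cn2C(=O)OC(C)(C)C
F6 | step 4 | tert-butyl 5-(benzyloxy)-3-{4-[1-(tert-butoxycarbonyl)-5-methoxyindol-3-yl]-2,3,5,6-tetramethoxyphenyl}indole-1-carboxylate | COc1ccc2c(c1)c(-c1c(OC)c(OC)c(-c3cn(C(=O)OC(C)(C)C)c4ccc(OCc5ccccc5)cc34)c(OC)c1OC)cn2C(=O)OC(C)(C)C
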